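Count the reagent spent, not the percent converted.

| setting | beta | alpha | theta | epsilon | Thursday's | Saturday's | Monday's | Sunday's | Friday's |
|---|---|---|---|---|---|---|---|---|---|
| starting material | 0.0086 M | 0.028 M | 0.062 M | 0.020 M | 0.012 M | 0.020 M | 0.020 M | 0.020 M | 0.060 M |
| reagent | 0.022 M | 0.022 M | 0.022 M | 0.022 M | 0.0400 M | 0.0220 M | 0.0600 M | 0.00600 M | 0.0400 M |
| initiator | 0.50 mM | 0.50 mM | 0.50 mM | 0.41 mM | 0.30 mM | 0.50 mM | 0.50 mM | 0.50 mM | 0.50 mM |
| remark | run made earlier | run made earlier | run made earlier | run made earlier |  |  |  |  |  |
| time |  |  |  |  | 30 min | 30 min | 30 min | 30 min | 30 min |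

| run | time / min | target / % | starting material / % |
|---|---|---|---|
| beta | 1.50 | 10.5 | 88.5 |
| beta | 3.00 | 20.9 | 78.6 |
| beta | 6.00 | 38.5 | 59.7 |
| beta | 12.0 | 67.1 | 31.3 |
| beta | 20.0 | 89.6 | 6.6 |
| alpha | 4.00 | 9.3 | 91.8 |
| alpha | 8.00 | 16.3 | 84.0 |
| alpha | 12.0 | 22.0 | 76.9 |
| alpha | 15.0 | 26.3 | 74.1 |
| alpha | 20.0 | 32.0 | 67.8 |
| theta | 2.00 | 2.2 | 97.8 |
| theta | 5.00 | 4.5 | 95.0 |
| theta | 10.0 | 10.0 | 90.6 |
| theta | 15.0 | 12.0 | 87.4 |
| theta | 20.0 | 14.6 | 85.5 |
| epsilon | 4.00 | 10.9 | 90.3 |
| epsilon | 8.00 | 19.2 | 80.7 |
| epsilon | 12.0 | 26.3 | 73.5 |
| epsilon | 15.0 | 31.1 | 67.0 |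
| epsilon | 20.0 | 37.8 | 62.2 |

(standard deviation of a reading: 0.5 percentage points)

- ranking by amount of target, in percent of the starting material charged, from high to low, at 30 min (Thursday's / Saturday's / Monday's / Sunday's / Friday's)
- the amount of target, in percent of the starting material charged of the flask you put first, at 30 min
- the amount of target, in percent of the starting material charged of the flask you put last, at 30 min



Alpha and theta look nearly the same, with equal c(reagent) and c(initiator), yet at 20.0 min alpha shows 32.0 % of target and theta 14.6 %. In concentration these readings are nearly the same amount, 0.00896 M against 0.00905 M, although theta holds 2.21 times the c(starting material). So I take the rate as zero order in c(starting material), and nearly one molar amount divided by two different charges gives the two percentages. Epsilon, with 0.820 of alpha's initiator, makes 0.844 of alpha's amount, so I take the rate as first order in c(initiator).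

The concentration left to set the pace is c(reagent). I assume a pseudo-first-order loss of reagent and read alpha as ln(1/(1 − share spent)): 0.233 at 8.00 min and 0.523 at 20.0 min. Carrying that slope on to 30 min gives 0.765, hence 53.5 %. This is the spent share, the fraction of its own reagent charge a flask with 0.50 mM initiator has used by 30 min while starting material lasts.

Target in percent is then the spent share times c(reagent)/c(starting material), up to the charge. My reckoning gives Saturday's 58.8 %, Friday's 35.6 % and Sunday's 16.0 %. The same product is 1.60 for Monday's and, with the exponent scaled to its initiator, 1.23 for Thursday's. Both exceed the charge, so starting material is the limiting reagent there, and I rank Monday's first for its wider margin.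

The forecast reads Monday's > Thursday's > Saturday's > Friday's > Sunday's, with 99.8 % first and 15.7 % last. It rests on “the reaction is zero order in it until it is nearly gone”, and its reagent consumed, 52%, stands beside my 53.5 %.

The simulation gives Monday's > Thursday's > Saturday's > Friday's > Sunday's, with 98.9 % first and 15.6 % last, so the forecast's order stands and both its amounts fall within tolerance.

    starting material + second chain carrier → by-product + first chain carrier (k = 1.97 × 10⁵ M⁻¹ s⁻¹)
    reagent + first chain carrier → target + second chain carrier (k = 17700 M⁻¹ s⁻¹)
    starting material + initiating radical → capped initiator + first chain carrier (k = 1.16 × 10⁶ M⁻¹ s⁻¹)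
    2 second chain carrier → ended chains (k = 1.60 × 10⁸ M⁻¹ s⁻¹)
    first chain carrier → ended carrier (k = 8.76 s⁻¹)
    initiator → 2 initiating radical (k = 2.51 × 10⁻⁴ s⁻¹)

Sunday's has spent 52.0 % of its reagent, and for Monday's neighbour with 0.015 M reagent the spent share gives 40.1 % against a simulated 38.9 %. Monday's target has come to rest: 0.14 % starting material remains, and ten times the time takes its target from 98.9 % to 99.0 %. Its answer shifts by 5 points if read at 19.3 min or charged with 0.0398 M reagent. Sunday's has not come to rest: 83 % starting material and 64 % initiator remain, and at 300 min its target reaches 25.9 %, under the 30.0 % its reagent charge allows.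

All runs were computed for an exercise; scatter was added.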